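## Structural features

The target 11 is a 4H-chromen-4-one. Benzene ring A (C4a, C5, C6, C7, C8, C8a) is fused along the C4a–C8a bond to γ-pyrone ring B (O1, C2, C3, C4). Ring A is hexasubstituted: hydroxyl groups on C5 and C7, methyl groups on C6 and C8, the ring oxygen O1 on C8a and the carbonyl carbon C4 on C4a. Ring B carries only an unbranched nonadecyl chain on C2 and a hydrogen on C3. There is no stereocenter and no configured double bond, so nothing stereochemical has to be set or preserved.

The fragile parts are the electron-rich phloroglucinol nucleus (air oxidation of its phenolates, C-alkylation with loss of aromaticity) and the γ-pyrone, which hot aqueous base opens at C2. The C19 chain makes every late compound waxy and poorly soluble in polar media.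

Ring B is not the problem, because any ortho-hydroxyaryl 1,3-diketone closes to it. The real difficulty is the regiodefined, fully substituted ring A. By substitution chemistry it would need two C-methylations and one C-acylation on a nucleus that becomes more reactive with each step.

The feature that the key step exploits is the path C5–C6–C7–C8–C8a–C4a–C4–C3–C2. Every second carbon (C5, C7, C8a, C4, C2) bears oxygen and the carbons between are CH or C–CH3, so rings A and B together are one folded poly-β-carbonyl chain with methyl branches at C6 and C8. A second feature is the local mirror plane of ring A through C4a and C7, which makes the oxygens on C5 and C8a equivalent until ring B is closed.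

## Logic of the disconnections

The route in one sentence: ring A is made rather than bought, by opening the 2-pyrone ring of 8 with methoxide and closing the liberated ester onto the side-chain methylene (Claisen), after which acid closes ring B.

**11 to 10.** Cut: the enol ether bond O1–C2 of ring B, with formal addition of water at C2.
- Reason: this is the retro-cyclodehydration of an ortho-hydroxyaryl 1,3-diketone, the one trivially reversible bond of the bicycle.
- Gain: a bicycle becomes a monocyclic arene with an open side chain, and the mirror plane through C4a and C7 is restored.
- Demand: an acid-catalysed closure that tolerates free phenols and can run in the flask of the preceding reaction. No regiochemical demand arises, since both ortho oxygens are equivalent.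

**10 to 8 by way of 9 (key disconnection).** Cut: C4a–C5 of ring A, which unfolds the benzene ring to the chain 9. The oxygen on C8a is then tied to C5 as a lactone, which gives 8.
- Reason: in the unfolded chain C4a is a methylene between two ketones (C4 and C8a) and C5 is the chain terminus at the acid oxidation level. The bond therefore has natural Claisen polarity and copies the fold presumed for the biosynthesis.
- Why 8 and not 9: 9 is not a storable compound, whereas 8 is its stable cyclic form with fewer acidic sites.
- Gain: a hexasubstituted benzene is exchanged for a 2-pyrone whose carbons (future C5 to C8a) receive their substituents from chain assembly, not from aromatic substitution. No protecting group is needed.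
- Demand: the lactone must open, and Claisen closure from C4a must win over every aldol closure of the chain.

**8 to 4 + 7.** Cut: C4–C4a (side-chain C1′–C2′ of 8).
- Reason: the cut separates the polar head (all ring A carbons plus C4a) from the lipid tail (C4, C3, C2 and the chain). It uses C4a as the vinylogous methyl carbon of 4 and C4 as the ester carbon of 7.
- Gain: a convergent union of two fragments, each made in one or two steps.
- Demand: the carbanion must form only at the C6 methyl of 4, and it must acylate an ester that owns an acidic methylene. For that reason 7 is offered as its enolate salt.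

**7 to 5 + 6.** Cut: the bond between the first and second carbon of the nonadecyl chain (C4–C5 of 7).
- Reason: the odd C19 chain is best composed of an even C18 halide and the terminal carbon of an acetoacetate.
- Gain: two bulk chemicals.
- Demand: alkylation at the γ-carbon only, hence the dianion.

**4 to 3.** Cut: the lactone bond O1–C2 of the pyrone.
- Reason: a 3,5-dioxo ester lactonizes through its C5 enol oxygen.
- Gain: a ring is exchanged for an open chain.
- Demand: O-closure (lactone), not C-closure, which a mild amidine base secures.

**3 to 1 + 2.** Cut: C4–C5 of 3 (future C8–C8a).
- Reason: the cut leaves a propionate-derived keto ester that already holds both methyl branches (future C6 and C8 methyls) and an acetyl donor that brings C8a and C4a.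
- Gain: two small starting materials.
- Demand: γ-acylation without proton quench by the more acidic product.

## Other disconnections considered

**Alternative 1:** (the first that comes to mind)
- Cut: O1–C2 and C2–C3, with ring A kept intact.
- Forward key step: a Baker–Venkataraman acyl shift. The protected acetophenone 1-[2-hydroxy-4,6-bis(methoxymethoxy)-3,5-dimethylphenyl]ethan-1-one A1 would be O-acylated with the C20 acid chloride to the aryl ester A2. Base would move the acyl group to the acetyl methyl, and acid would close ring B and remove the acetals.
- Ground for preferring the chosen plan: the key step of this alternative solves only the easy ring. The hexasubstituted ring A is left to electrophilic substitution on the parent triphenol, where every C-methylation raises the nucleophilicity, geminal methylation with dearomatization competes, and two of three hydroxyl groups must be differentiated by protection. The count of operations before A1 alone should exceed the whole chosen route.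

**Alternative 2:**
- Cut: C4–C4a and O1–C2.
- Forward key step: thermal (Mentzer-type) or P2O5-promoted (Simonis) union of 2,4-dimethylbenzene-1,3,5-triol A3 with the β-keto ester 7, through its acylketene.
- Ground: the plan is short, but nothing in the structure decides between C-acylation at the one free ring carbon (chromone) and O-acylation followed by Pechmann closure. The latter path leads to the isomeric coumarin 5,7-dihydroxy-6,8-dimethyl-4-nonadecyl-2H-chromen-2-one A4. In addition, A3 carries the same C-methylation problem as Alternative 1. In the chosen plan the C4–C4a bond exists before ring A does, so this ambiguity cannot arise.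

**Alternative 3:**
- Cut: C4a–C5, C5–C6 and C7–C8.
- Forward key step: a Danheiser benzannulation.
  - Photochemical Wolff rearrangement of the diazo ketone 2-(2-diazopropanoyl)-6-nonadecyl-4H-pyran-4-one A5 would give the pyronyl(methyl)ketene A7.
  - A7 would add the siloxyalkyne triisopropyl(prop-1-yn-1-yloxy)silane A6 in a [2+2] reaction.
  - Four-electron opening and six-electron electrocyclization onto C3 of the pyrone would then give the 7-O-silyl chromone A8, and desilylation would follow.
- Ground: the regiochemistry is well defined, but three points count against it. A5 should cost about five steps (pyrone carboxylate, ethyl ketone, diazo transfer) and A6 is a sensitive reagent that has to be made. The light needed for the Wolff step also excites the γ-pyrone chromophore, which has photochemistry of its own. A final deprotection is added. The chosen plan reaches the same ring in fewer steps and with no protecting group.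

Key step: step 5

Assumption: 1 is taken as a catalogue compound (it is the Claisen self-condensation product of methyl propanoate). All poly-β-carbonyl compounds are written as keto tautomers, and their enolizable stereocenters are left unspecified because they are configurationally labile and vanish on aromatization.

## Steps

**Step 1**
Reactants: 1 methyl 2-methyl-3-oxopentanoate; 2 N-methoxy-N-methylacetamide
Product: 3 methyl 2,4-dimethyl-3,5-dioxohexanoate
Conditions: LiN(iPr)2 (2.1 equiv), THF, −78 to 0 °C; then 2, −78 to 0 °C; aq. HCl
Reagents that add atoms: none
Why: γ-Acylation of a β-keto ester dianion (Weiler type): the second, less stabilized carbanion at C4 of 1 is the more nucleophilic site and attacks the Weinreb amide, whose lithium-chelated tetrahedral adduct should survive until the quench, so that the more acidic product neither protonates unreacted dianion nor is acylated again. The two stereocenters of 3 are enolizable and disappear in step 2, so their configuration is irrelevant.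

**Step 2**
Reactants: 3 methyl 2,4-dimethyl-3,5-dioxohexanoate
Product: 4 4-hydroxy-3,5,6-trimethyl-2H-pyran-2-one
Conditions: DBU (1.5 equiv), toluene, reflux; aq. HCl
Reagents that add atoms: none
Why: Base-induced enol lactonization of a 3,5-dioxo ester: the C5 enolate oxygen attacks the ester carbonyl (6-exo-trig), methoxide leaves, and the aromatic 4-oxido-2-pyrone salt is the thermodynamic sink. This is the standard entry to 3,5-dimethyl-4-hydroxy-2-pyrones.

**Step 3**
Reactants: 5 methyl acetoacetate; 6 1-bromooctadecane
Product: 7 methyl 3-oxodocosanoate
Conditions: LiN(iPr)2 (2.1 equiv), THF, 0 °C; then 6, 0 °C to rt; aq. HCl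
Reagents that add atoms: none
Why: Weiler γ-alkylation: the terminal carbanion of the dianion of 5 displaces bromide from the primary halide (SN2), while the remaining stabilized enolate is too unreactive for a second alkylation. The C18 halide plus the terminal carbon of 5 make up the nonadecyl chain on the ketone.

**Step 4**
Reactants: 4 4-hydroxy-3,5,6-trimethyl-2H-pyran-2-one; 7 methyl 3-oxodocosanoate
Product: 8 6-(2,4-dioxotricosyl)-4-hydroxy-3,5-dimethyl-2H-pyran-2-one
Conditions: 4 (2 equiv), LiN(iPr)2 (4.1 equiv), THF, −78 to 0 °C; lithium enolate of 7 (from 7 and LiN(iPr)2, 1.0 equiv, THF, −78 °C) added, 0 °C to rt; aq. HCl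
Reagents that add atoms: none
Why: Claisen acylation of a lateral (vinylogous) carbanion: two equivalents of base remove the 4-OH proton and one proton of the C6 methyl group, the only methyl conjugated with the carbonyl system through C5=C6 (the methyls on C3 and C5 are merely allylic). This strongly basic carbanion attacks the ester carbonyl of the enolate salt of 7, whose ketone and acidic methylene are masked by the prior enolization; acylation of polyanions by salts of β-keto esters is a known chain extension of poly-β-carbonyl chemistry. The second equivalent of the dianion of 4 takes up the new acidic proton at C1′ and is recovered as 4.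

**Step 5**
Reactants: 8 6-(2,4-dioxotricosyl)-4-hydroxy-3,5-dimethyl-2H-pyran-2-one
Product: 11 5,7-dihydroxy-6,8-dimethyl-2-nonadecyl-4H-chromen-4-one, via open-chain tetraoxo ester 9 (not isolated), via aryl 1,3-diketone 10 (not isolated)
Conditions: Mg(OMe)2 (10 equiv), MeOH–THF, reflux, argon; then conc. HCl to pH 1, reflux
Reagents that add atoms: magnesium dimethoxide, C[O-].C[O-].[Mg+2] (one methoxy group enters 9 and leaves again as methanol on closure to 10; no reagent atom stays in 11)
Why: Methoxide adds to the lactone carbonyl C2 of 8 and opens the 2-pyrone to the magnesium-chelated ester 9, in which the former side-chain methylene (C6 of 9, chain numbering from the ester carbon C1; future C4a) lies between two ketones and can reach C1 (future C5) through a six-membered ring. Its enolate attacks the ester in a 6-(enolexo)-exo-trig Claisen closure, methoxide leaves, and enolization to the phloroglucinol 10 makes the new C4a–C5 bond irreversible. The closest known reaction type is the recyclization of 6-(2-oxoalkyl)-4-hydroxy-2-pyrones to acylphloroglucinols by Mg(OMe)2, the laboratory copy of the Claisen fold of a polyketide chain. The step needs Claisen closure to win over aldol closure: with excess base the three more acidic positions of 9 (C4, C6, C8) are enolized, so every ketone oxygen is a magnesium-bound enolate oxygen, and the ester C1, whose neighbour C2–H is the least acidic proton because it is ester-flanked and methyl-substituted, is the only electrophilic carbonyl left, which of the nucleophilic carbons only C6 can reach in a six-membered ring. The substrate adds two safeguards: aldol attack from the methyl-bearing carbons C2 or C4 would create a quaternary ring carbon that cannot aromatize and so stays reversible, and the one aldol that could aromatize (C8 onto the C3 ketone) must hit the most hindered carbonyl, flanked by two CHMe groups. Acidification then lets an ortho-hydroxyl of 10 add to the distal ketone (6-exo-trig hemiketal) and lose water to give ring B. The aryl part of 10 has a mirror plane through C4a and C7, so both ortho-hydroxyls give the same chromone. No stereocenter is formed, and the labile stereocenters of 9 are erased by aromatization.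

## Compound list

1 | methyl 2-methyl-3-oxopentanoate (racemic, labile) | CCC(=O)C(C)C(=O)OC | starting material
2 | N-methoxy-N-methylacetamide | CC(=O)N(C)OC | starting material
3 | methyl 2,4-dimethyl-3,5-dioxohexanoate (labile diastereomers and enol forms) | CC(=O)C(C)C(=O)C(C)C(=O)OC | intermediate
4 | 4-hydroxy-3,5,6-trimethyl-2H-pyran-2-one | Cc1oc(=O)c(C)c(O)c1C | intermediate
5 | methyl acetoacetate (methyl 3-oxobutanoate) | CC(=O)CC(=O)OC | starting material
6 | 1-bromooctadecane | CCCCCCCCCCCCCCCCCCBr | starting material
7 | methyl 3-oxodocosanoate | CCCCCCCCCCCCCCCCCCCC(=O)CC(=O)OC | intermediate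
8 | 6-(2,4-dioxotricosyl)-4-hydroxy-3,5-dimethyl-2H-pyran-2-one | CCCCCCCCCCCCCCCCCCCC(=O)CC(=O)Cc1oc(=O)c(C)c(O)c1C | intermediate
9 | methyl 2,4-dimethyl-3,5,7,9-tetraoxooctacosanoate (present as magnesium chelate, not isolated) | CCCCCCCCCCCCCCCCCCCC(=O)CC(=O)CC(=O)C(C)C(=O)C(C)C(=O)OC | intermediate
10 | 1-(2,4,6-trihydroxy-3,5-dimethylphenyl)docosane-1,3-dione (not isolated) | CCCCCCCCCCCCCCCCCCCC(=O)CC(=O)c1c(O)c(C)c(O)c(C)c1O | intermediate
11 | 5,7-dihydroxy-6,8-dimethyl-2-nonadecyl-4H-chromen-4-one | CCCCCCCCCCCCCCCCCCCc1cc(=O)c2c(O)c(C)c(O)c(C)c2o1 | target

## Step count and least certain steps

Total step count: 5. Longest linear sequence: 4 (steps 1, 2, 4, 5). The second branch (step 3) joins at step 4.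

**Step 5 (key step).**
- What may go wrong:
  - Misfolding of the opened chain, that is aldol closure from the second active methylene (C8 of 9) whenever enolization is incomplete.
  - Slow methanolysis of the electron-rich, doubly methylated pyrone anion.
  - Retro-Claisen cleavage of the chain by methoxide on long heating.
- Fallback: it sets out from 4 and comes back to the route at 10. It moves the ring transformation to the shorter chain, where only one doubly activated methylene exists, and attaches the lipid afterwards.
  - The dianion of 4 is acylated with 2 to 4-hydroxy-3,5-dimethyl-6-(2-oxopropyl)-2H-pyran-2-one F1.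
  - Mg(OMe)2 in MeOH should recyclize this to 1-(2,4,6-trihydroxy-3,5-dimethylphenyl)ethan-1-one F2.
  - The polyanion of F2 (LiN(SiMe3)2, 5 equiv, THF, −78 °C) is acylated at the acetyl methyl with icosanoyl chloride to give 10.
  - 10 is closed with HCl as in the second half of step 5.

**Step 4.**
- What may go wrong: proton transfer from the enolate of 7 to the dianion of 4, which would leave an unreactive dianion of 7. The low electrophilicity of an anionic ester adds to this, so conversion may stall.
- Fallback: it sets out from 7 (with 4) and comes back at 8. It replaces the anionic acyl donor by a neutral, masked one, so that the coupling becomes an ordinary ester acylation.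
  - 7 is ketalized (ethylene glycol, TsOH, toluene, Dean–Stark) to methyl 2-(2-nonadecyl-1,3-dioxolan-2-yl)acetate F3.
  - The dianion of 4 is acylated with F3 to 4-hydroxy-3,5-dimethyl-6-[3-(2-nonadecyl-1,3-dioxolan-2-yl)-2-oxopropyl]-2H-pyran-2-one F4.
  - Aqueous acetic acid removes the ketal to give 8.

**Step 1.**
- What may go wrong: incomplete second deprotonation at the secondary C4 position, acylation at C2, or early collapse of the tetrahedral adduct followed by proton quench of the dianion.
- Fallback: it sets out from 1 and comes back at 3. It exchanges acylation for aldol addition and oxidation.
  - The dianion of 1 adds to acetaldehyde to give methyl 5-hydroxy-2,4-dimethyl-3-oxohexanoate F5.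
  - Dess–Martin periodinane in CH2Cl2 oxidizes this to 3.

**Step 3.**
- What may go wrong: a sluggish SN2 reaction, because the C18 bromide is poorly soluble in cold THF, and self-condensation of the dianion on warming.
- Fallback: it sets out from 5 and comes back at 7. It builds the ketone by acylation instead of alkylation.
  - The sodium enolate of 5 (NaH, THF) is C-acylated with icosanoyl chloride to methyl 2-acetyl-3-oxodocosanoate F6.
  - Catalytic NaOMe in MeOH removes the less hindered acetyl group to give 7.

## Further compounds

F1 | step 5 | 4-hydroxy-3,5-dimethyl-6-(2-oxopropyl)-2H-pyran-2-one | CC(=O)Cc1oc(=O)c(C)c(O)c1C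
F2 | step 5 | 1-(2,4,6-trihydroxy-3,5-dimethylphenyl)ethan-1-one | CC(=O)c1c(O)c(C)c(O)c(C)c1O
F3 | step 4 | methyl 2-(2-nonadecyl-1,3-dioxolan-2-yl)acetate | CCCCCCCCCCCCCCCCCCCC1(CC(=O)OC)OCCO1
F4 | step 4 | 4-hydroxy-3,5-dimethyl-6-[3-(2-nonadecyl-1,3-dioxolan-2-yl)-2-oxopropyl]-2H-pyran-2-one | CCCCCCCCCCCCCCCCCCCC1(CC(=O)Cc2oc(=O)c(C)c(O)c2C)OCCO1
F5 | step 1 | methyl 5-hydroxy-2,4-dimethyl-3-oxohexanoate (mixture of diastereomers) | CC(O)C(C)C(=O)C(C)C(=O)OC
F6 | step 3 | methyl 2-acetyl-3-oxodocosanoate | CCCCCCCCCCCCCCCCCCCC(=O)C(C(C)=O)C(=O)OC
A1 | alternative 1 | 1-[2-hydroxy-4,6-bis(methoxymethoxy)-3,5-dimethylphenyl]ethan-1-one | CC(=O)c1c(O)c(C)c(OCOC)c(C)c1OCOC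
A2 | alternative 1 | 2-acetyl-3,5-bis(methoxymethoxy)-4,6-dimethylphenyl icosanoate | CCCCCCCCCCCCCCCCCCCC(=O)Oc1c(C)c(OCOC)c(C)c(OCOC)c1C(C)=O
A3 | alternative 2 | 2,4-dimethylbenzene-1,3,5-triol | Cc1c(O)cc(O)c(C)c1O
A4 | alternative 2 | 5,7-dihydroxy-6,8-dimethyl-4-nonadecyl-2H-chromen-2-one | CCCCCCCCCCCCCCCCCCCc1cc(=O)oc2c(C)c(O)c(C)c(O)c12
A5 | alternative 3 | 2-(2-diazopropanoyl)-6-nonadecyl-4H-pyran-4-one | CCCCCCCCCCCCCCCCCCCc1cc(=O)cc(o1)C(=O)C(C)=[N+]=[N-]
A6 | alternative 3 | triisopropyl(prop-1-yn-1-yloxy)silane | CC#CO[Si](C(C)C)(C(C)C)C(C)C
A7 | alternative 3 | 2-(6-nonadecyl-4-oxo-4H-pyran-2-yl)prop-1-en-1-one (ketene) | CCCCCCCCCCCCCCCCCCCc1cc(=O)cc(o1)C(C)=C=O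
A8 | alternative 3 | 5-hydroxy-6,8-dimethyl-2-nonadecyl-7-[(triisopropylsilyl)oxy]-4H-chromen-4-one | CCCCCCCCCCCCCCCCCCCc1cc(=O)c2c(O)c(C)c(O[Si](C(C)C)(C(C)C)C(C)C)c(C)c2o1
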